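**Retrosynthetic overview**

- The acid comes from its methyl ester, and the (1E,3E)-diene from dehydration of a homoallylic alcohol.
- Key C–C bond (side-chain C1'–C2'): α-selective carbonyl allylation of an enantiopure 2-formyl-2-methylchroman with the allylbarium reagent of an (E)-C15 allylic chloride.
- The allylic chloride comes from dihydro-β-ionone (cyclohexene ring bought intact) by Horner–Wadsworth–Emmons olefination, reduction and chlorination.
- The chroman aldehyde comes from a tertiary alcohol by intramolecular Pd-catalysed aryl C–O coupling, then C6 bromination, carbonylation, debenzylation and oxidation.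
- The stereocentre comes from (S)-2-methylglycidol (Sharpless epoxidation of methallyl alcohol), opened by 2-bromobenzyl Grignard. Ring order: oxirane (step 1, opened in step 4), then the dihydropyran ring (step 5); the benzene and cyclohexene rings are bought.

Assumption: the SMILES is read as the (2R) acid with a (1E,3E) diene; dihydro-β-ionone, methallyl alcohol and 2-bromobenzyl bromide are bought.

**Route**

Step 1
Reactants: 1 2-methylprop-2-en-1-ol (methallyl alcohol)
Product: 3 [(2R)-2-methyloxiran-2-yl]methyl 4-nitrobenzoate, via (S)-2-methylglycidol 2 (not isolated)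
Conditions: Ti(OiPr)4 (5 mol %), diisopropyl L-(+)-tartrate (6 mol %), cumene hydroperoxide, 4 Å sieves, CH2Cl2, −20 °C; P(OMe)3; then 4-nitrobenzoyl chloride, Et3N, 0 °C; recrystallised
Reagents that add atoms: cumene hydroperoxide, CC(C)(OO)c1ccccc1; 4-nitrobenzoyl chloride, O=C(Cl)c1ccc(cc1)[N+](=O)[O-]
Why: Sharpless asymmetric epoxidation with the L-(+)-tartrate catalyst gives the (S)-epoxy alcohol (about 95% ee), and esterification in the flask gives a crystalline 4-nitrobenzoate that is recrystallised to >99% ee, which sets the only stereocentre of the target (the R descriptor of the ester reflects CIP ranking only).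

Step 2
Reactants: 3 [(2R)-2-methyloxiran-2-yl]methyl 4-nitrobenzoate
Product: 2 [(2S)-2-methyloxiran-2-yl]methanol ((S)-2-methylglycidol)
Conditions: K2CO3 (10 mol %), MeOH, 0 °C; distilled
Reagents that add atoms: none
Why: Base-catalysed transesterification frees the epoxy alcohol without opening the epoxide, and the Payne rearrangement of its alkoxide is degenerate and returns the same enantiomer, so no ee is lost.

Step 3
Reactants: 2 [(2S)-2-methyloxiran-2-yl]methanol
Product: 4 (2R)-2-[(benzyloxy)methyl]-2-methyloxirane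
Conditions: NaH, BnBr, Bu4NI (cat.), THF, 0 °C to rt
Reagents that add atoms: benzyl bromide, BrCc1ccccc1
Why: Williamson ether synthesis protects the primary hydroxyl as a benzyl ether that survives the Grignard, palladium and bromination steps, with the stereocentre untouched (S to R is a CIP ranking change only).

Step 4
Reactants: 4 (2R)-2-[(benzyloxy)methyl]-2-methyloxirane; 5 1-bromo-2-(bromomethyl)benzene (2-bromobenzyl bromide)
Product: 7 (2R)-1-(benzyloxy)-4-(2-bromophenyl)-2-methylbutan-2-ol, via (2-bromobenzyl)magnesium bromide 6 (not isolated)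
Conditions: 5, Mg, Et2O, 0 °C; then 4, CuI (10 mol %), THF, −30 to 0 °C
Reagents that add atoms: none
Why: Copper-catalysed SN2 opening of the 2,2-disubstituted epoxide by the benzylic Grignard reagent occurs at the unsubstituted CH2, so no bond at the stereocentre is broken and the tertiary alcohol keeps the configuration.

Step 5
Reactants: 7 (2R)-1-(benzyloxy)-4-(2-bromophenyl)-2-methylbutan-2-ol
Product: 8 (2R)-2-[(benzyloxy)methyl]-2-methyl-3,4-dihydro-2H-chromene
Conditions: Pd(OAc)2 (3 mol %), 2-(di-tert-butylphosphino)-1,1'-binaphthyl (4 mol %), Cs2CO3, toluene, 80 °C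
Reagents that add atoms: none
Why: Intramolecular Buchwald-type palladium-catalysed C–O coupling of the aryl bromide with the tertiary alkoxide (no hydrogen on the carbinol carbon to lose) closes the six-membered ring at the aryl carbon and leaves the stereocentre untouched.

Step 6
Reactants: 8 (2R)-2-[(benzyloxy)methyl]-2-methyl-3,4-dihydro-2H-chromene
Product: 9 (2R)-2-[(benzyloxy)methyl]-6-bromo-2-methyl-3,4-dihydro-2H-chromene
Conditions: NBS (1.05 equiv), MeCN, 0 °C to rt, dark
Reagents that add atoms: N-bromosuccinimide, O=C1CCC(=O)N1Br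
Why: Electrophilic aromatic bromination goes para to the ring oxygen (C6), since C8 is more hindered and the benzyl ether ring is not activated.

Step 7
Reactants: 9 (2R)-2-[(benzyloxy)methyl]-6-bromo-2-methyl-3,4-dihydro-2H-chromene
Product: 10 methyl (2R)-2-[(benzyloxy)methyl]-2-methyl-3,4-dihydro-2H-chromene-6-carboxylate
Conditions: Pd(OAc)2 (3 mol %), Xantphos (6 mol %), CO (1 atm), MeOH, Et3N, toluene, 80 °C
Reagents that add atoms: carbon monoxide, [C-]#[O+]; methanol, CO
Why: Palladium-catalysed alkoxycarbonylation (oxidative addition, CO insertion, methanolysis of the acylpalladium) turns the aryl bromide into the methyl ester under conditions inert to the benzyl ether.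

Step 8
Reactants: 10 methyl (2R)-2-[(benzyloxy)methyl]-2-methyl-3,4-dihydro-2H-chromene-6-carboxylate
Product: 11 methyl (2R)-2-(hydroxymethyl)-2-methyl-3,4-dihydro-2H-chromene-6-carboxylate
Conditions: H2 (1 atm), 10% Pd/C, EtOAc/MeOH, rt
Reagents that add atoms: none
Why: Catalytic hydrogenolysis cleaves only the O-benzyl bond, as the aryl ester and the non-benzylic C2–O bond of the chroman are inert.

Step 9
Reactants: 11 methyl (2R)-2-(hydroxymethyl)-2-methyl-3,4-dihydro-2H-chromene-6-carboxylate
Product: 12 methyl (2R)-2-formyl-2-methyl-3,4-dihydro-2H-chromene-6-carboxylate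
Conditions: Dess–Martin periodinane, CH2Cl2, 0 °C to rt
Reagents that add atoms: none
Why: Dess–Martin oxidation gives an aldehyde with no α-hydrogen, so it cannot enolise or epimerise.

Step 10
Reactants: 13 4-(2,6,6-trimethylcyclohex-1-en-1-yl)butan-2-one (dihydro-β-ionone)
Product: 14 ethyl (2E)-3-methyl-5-(2,6,6-trimethylcyclohex-1-en-1-yl)pent-2-enoate
Conditions: triethyl phosphonoacetate, NaH, THF, 0 °C to reflux; E isomer separated on SiO2
Reagents that add atoms: triethyl phosphonoacetate, CCOC(=O)CP(=O)(OCC)OCC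
Why: Horner–Wadsworth–Emmons olefination of the methyl ketone gives the trisubstituted enoate mainly as the E isomer (about 4:1), and the minor Z isomer is removed by chromatography.

Step 11
Reactants: 14 ethyl (2E)-3-methyl-5-(2,6,6-trimethylcyclohex-1-en-1-yl)pent-2-enoate
Product: 15 (2E)-3-methyl-5-(2,6,6-trimethylcyclohex-1-en-1-yl)pent-2-en-1-ol
Conditions: i-Bu2AlH (2.2 equiv), CH2Cl2, −78 to 0 °C
Reagents that add atoms: none
Why: 1,2-Reduction of the enoate by i-Bu2AlH gives the allylic alcohol without touching either C=C bond.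

Step 12
Reactants: 15 (2E)-3-methyl-5-(2,6,6-trimethylcyclohex-1-en-1-yl)pent-2-en-1-ol
Product: 17 2-[(3E)-5-chloro-3-methylpent-3-en-1-yl]-1,3,3-trimethylcyclohex-1-ene, via allylic mesylate 16 (not isolated)
Conditions: MsCl, LiCl, 2,4,6-collidine, DMF, 0 °C
Reagents that add atoms: lithium chloride, [Li+].[Cl-]
Why: Collington–Meyers chlorination (mesylate formed in the flask and displaced by chloride in an SN2 reaction) gives the primary allylic chloride without allylic transposition or E/Z isomerisation.

Step 13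
Reactants: 17 2-[(3E)-5-chloro-3-methylpent-3-en-1-yl]-1,3,3-trimethylcyclohex-1-ene; 12 methyl (2R)-2-formyl-2-methyl-3,4-dihydro-2H-chromene-6-carboxylate
Product: 19 methyl (2R)-2-[(3E)-1-hydroxy-4-methyl-6-(2,6,6-trimethylcyclohex-1-en-1-yl)hex-3-en-1-yl]-2-methyl-3,4-dihydro-2H-chromene-6-carboxylate (mixture of C1' epimers), via allylbarium chloride 18 (not isolated)
Conditions: BaI2, Li/biphenyl (lithium biphenylide LiC12H10, 2 equiv), THF, rt; 17, −78 °C; then cannulated into 12 (1.05 equiv of 18), THF, −78 °C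
Reagents that add atoms: none
Why: Carbonyl allylation with an allylbarium reagent joins the two fragments, because γ,γ-disubstituted allylbarium reagents add to aldehydes through the unsubstituted α-carbon with retention of the E geometry and at −78 °C the aldehyde reacts much faster than the aryl ester; the new carbinol centre forms as an epimer mixture that is removed in step 14.

Step 14
Reactants: 19 methyl (2R)-2-[(3E)-1-hydroxy-4-methyl-6-(2,6,6-trimethylcyclohex-1-en-1-yl)hex-3-en-1-yl]-2-methyl-3,4-dihydro-2H-chromene-6-carboxylate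
Product: 21 methyl (2R)-2-methyl-2-[(1E,3E)-4-methyl-6-(2,6,6-trimethylcyclohex-1-en-1-yl)hexa-1,3-dien-1-yl]-3,4-dihydro-2H-chromene-6-carboxylate, via secondary mesylate 20 (not isolated)
Conditions: MsCl, Et3N, CH2Cl2, 0 °C; then DBU, toluene, 90 °C
Reagents that add atoms: none
Why: Mesylation then base-induced anti E2 elimination can only remove the allylic C2' hydrogens (C2 of the chroman is quaternary), and the transition state with the chroman and vinyl groups anti gives the conjugated E alkene from both epimers.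

Step 15
Reactants: 21 methyl (2R)-2-methyl-2-[(1E,3E)-4-methyl-6-(2,6,6-trimethylcyclohex-1-en-1-yl)hexa-1,3-dien-1-yl]-3,4-dihydro-2H-chromene-6-carboxylate
Product: 22 (2R)-2-methyl-2-[(1E,3E)-4-methyl-6-(2,6,6-trimethylcyclohex-1-en-1-yl)hexa-1,3-dien-1-yl]-3,4-dihydro-2H-chromene-6-carboxylic acid
Conditions: LiOH·H2O, THF/MeOH/H2O, 40 °C; then 0.5 M HCl to pH 4, 0 °C
Reagents that add atoms: lithium hydroxide, [Li+].[OH-]
Why: Saponification of the methyl ester under basic conditions, followed by brief mild acidification, preserves the acid-labile tertiary allylic aryl ether, the diene and the stereocentre.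

**Compound list**

1 | 2-methylprop-2-en-1-ol (methallyl alcohol) | C=C(C)CO | starting material
2 | [(2S)-2-methyloxiran-2-yl]methanol ((S)-2-methylglycidol) | OC[C@@]1(C)CO1 | intermediate
3 | [(2R)-2-methyloxiran-2-yl]methyl 4-nitrobenzoate | O=C(OC[C@@]1(C)CO1)c1ccc(cc1)[N+](=O)[O-] | intermediate
4 | (2R)-2-[(benzyloxy)methyl]-2-methyloxirane | c1ccccc1COC[C@@]1(C)CO1 | intermediate
5 | 1-bromo-2-(bromomethyl)benzene (2-bromobenzyl bromide) | BrCc1ccccc1Br | starting material
6 | (2-bromobenzyl)magnesium bromide | Br[Mg]Cc1ccccc1Br | intermediate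
7 | (2R)-1-(benzyloxy)-4-(2-bromophenyl)-2-methylbutan-2-ol | c1ccccc1COC[C@@](O)(C)CCc1ccccc1Br | intermediate
8 | (2R)-2-[(benzyloxy)methyl]-2-methyl-3,4-dihydro-2H-chromene | c1ccccc1COC[C@@]1(C)CCc2ccccc2O1 | intermediate
9 | (2R)-2-[(benzyloxy)methyl]-6-bromo-2-methyl-3,4-dihydro-2H-chromene | c1ccccc1COC[C@@]1(C)CCc2cc(Br)ccc2O1 | intermediate
10 | methyl (2R)-2-[(benzyloxy)methyl]-2-methyl-3,4-dihydro-2H-chromene-6-carboxylate | c1ccccc1COC[C@@]1(C)CCc2cc(C(=O)OC)ccc2O1 | intermediate
11 | methyl (2R)-2-(hydroxymethyl)-2-methyl-3,4-dihydro-2H-chromene-6-carboxylate | OC[C@@]1(C)CCc2cc(C(=O)OC)ccc2O1 | intermediate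
12 | methyl (2R)-2-formyl-2-methyl-3,4-dihydro-2H-chromene-6-carboxylate | O=C[C@@]1(C)CCc2cc(C(=O)OC)ccc2O1 | intermediate
13 | 4-(2,6,6-trimethylcyclohex-1-en-1-yl)butan-2-one (dihydro-β-ionone) | CC(=O)CCC1=C(C)CCCC1(C)C | starting material
14 | ethyl (2E)-3-methyl-5-(2,6,6-trimethylcyclohex-1-en-1-yl)pent-2-enoate | CCOC(=O)/C=C(\C)CCC1=C(C)CCCC1(C)C | intermediate
15 | (2E)-3-methyl-5-(2,6,6-trimethylcyclohex-1-en-1-yl)pent-2-en-1-ol | OC/C=C(\C)CCC1=C(C)CCCC1(C)C | intermediate
16 | (2E)-3-methyl-5-(2,6,6-trimethylcyclohex-1-en-1-yl)pent-2-en-1-yl methanesulfonate | CS(=O)(=O)OC/C=C(\C)CCC1=C(C)CCCC1(C)C | intermediate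
17 | 2-[(3E)-5-chloro-3-methylpent-3-en-1-yl]-1,3,3-trimethylcyclohex-1-ene | ClC/C=C(\C)CCC1=C(C)CCCC1(C)C | intermediate
18 | chloro[(2E)-3-methyl-5-(2,6,6-trimethylcyclohex-1-en-1-yl)pent-2-en-1-yl]barium | Cl[Ba]C/C=C(\C)CCC1=C(C)CCCC1(C)C | intermediate
19 | methyl (2R)-2-[(3E)-1-hydroxy-4-methyl-6-(2,6,6-trimethylcyclohex-1-en-1-yl)hex-3-en-1-yl]-2-methyl-3,4-dihydro-2H-chromene-6-carboxylate (C1' epimers) | OC(C/C=C(\C)CCC1=C(C)CCCC1(C)C)[C@@]2(C)CCc3cc(C(=O)OC)ccc3O2 | intermediate
20 | methyl (2R)-2-[(3E)-1-(methanesulfonyloxy)-4-methyl-6-(2,6,6-trimethylcyclohex-1-en-1-yl)hex-3-en-1-yl]-2-methyl-3,4-dihydro-2H-chromene-6-carboxylate | CS(=O)(=O)OC(C/C=C(\C)CCC1=C(C)CCCC1(C)C)[C@@]2(C)CCc3cc(C(=O)OC)ccc3O2 | intermediate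
21 | methyl (2R)-2-methyl-2-[(1E,3E)-4-methyl-6-(2,6,6-trimethylcyclohex-1-en-1-yl)hexa-1,3-dien-1-yl]-3,4-dihydro-2H-chromene-6-carboxylate | CC1=C(CC/C(C)=C/C=C/[C@@]2(C)CCc3cc(C(=O)OC)ccc3O2)C(C)(C)CCC1 | intermediate
22 | (2R)-2-methyl-2-[(1E,3E)-4-methyl-6-(2,6,6-trimethylcyclohex-1-en-1-yl)hexa-1,3-dien-1-yl]-3,4-dihydro-2H-chromene-6-carboxylic acid | CC1=C(CC/C(C)=C/C=C/[C@@]2(C)CCc3cc(C(=O)O)ccc3O2)C(C)(C)CCC1 | target

**Step count**

Total: 15 steps. Longest linear sequence: 12 steps (steps 1–9, then 13–15); steps 10–12 form the second branch.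

**Steps most likely to fail, with fallbacks**

Step 13 (allylbarium addition). Risks are γ-attack giving the branched alcohol, Wurtz coupling of the chloride, and attack on the ester. The fallback makes the C1'=C2' bond directly by an E-selective Wittig olefination. It sets out from chloride 17, which is heated with PBu3 in MeCN to give tributyl[(2E)-3-methyl-5-(2,6,6-trimethylcyclohex-1-en-1-yl)pent-2-en-1-yl]phosphonium chloride F1. Deprotonation with KN(SiMe3)2 in THF at −78 °C gives tributyl[(2E)-3-methyl-5-(2,6,6-trimethylcyclohex-1-en-1-yl)pent-2-en-1-ylidene]phosphorane F2, which reacts with aldehyde 12. The fallback comes back to the route at diene ester 21, replacing steps 13 and 14.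

Step 14 (dehydration). Risks are slow elimination at the hindered carbinol, an E/Z mixture, or rearrangement through aryloxy participation. The fallback sets out from alcohol 19, which is treated with NaH, CS2 and then MeI in THF to give the S-methyl xanthate of alcohol 19 F3. Pyrolysis in refluxing xylene (Chugaev syn-elimination, no ionising leaving group) comes back to the route at 21.

Step 5 (palladium-catalysed etherification of a tertiary alcohol). Risks are slow reductive elimination and hydrodebromination. The fallback closes the ring by nucleophilic aromatic substitution and brings the C6 bromine in with the arene. It sets out from epoxide 4, which is opened (CuI cat., THF, −30 °C) by (5-bromo-2-fluorobenzyl)magnesium bromide F5, made from 4-bromo-2-(bromomethyl)-1-fluorobenzene F4 and Mg. This gives (2R)-1-(benzyloxy)-4-(5-bromo-2-fluorophenyl)-2-methylbutan-2-ol F6. Its sodium alkoxide (NaH, N-methylpyrrolidone, 110 °C) displaces fluoride intramolecularly and comes back to the route at bromochroman 9, replacing steps 4–6.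

**Further compounds**

F1 | step 13 | tributyl[(2E)-3-methyl-5-(2,6,6-trimethylcyclohex-1-en-1-yl)pent-2-en-1-yl]phosphonium chloride | CCCC[P+](CCCC)(CCCC)C/C=C(\C)CCC1=C(C)CCCC1(C)C.[Cl-]
F2 | step 13 | tributyl[(2E)-3-methyl-5-(2,6,6-trimethylcyclohex-1-en-1-yl)pent-2-en-1-ylidene]phosphorane | CCCCP(CCCC)(CCCC)=C/C=C(\C)CCC1=C(C)CCCC1(C)C
F3 | step 14 | methyl (2R)-2-methyl-2-[(3E)-4-methyl-1-{[(methylsulfanyl)carbonothioyl]oxy}-6-(2,6,6-trimethylcyclohex-1-en-1-yl)hex-3-en-1-yl]-3,4-dihydro-2H-chromene-6-carboxylate | CSC(=S)OC(C/C=C(\C)CCC1=C(C)CCCC1(C)C)[C@@]2(C)CCc3cc(C(=O)OC)ccc3O2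
F4 | step 5 | 4-bromo-2-(bromomethyl)-1-fluorobenzene | Fc1ccc(Br)cc1CBr
F5 | step 5 | (5-bromo-2-fluorobenzyl)magnesium bromide | Fc1ccc(Br)cc1C[Mg]Br
F6 | step 5 | (2R)-1-(benzyloxy)-4-(5-bromo-2-fluorophenyl)-2-methylbutan-2-ol | c1ccccc1COC[C@@](O)(C)CCc1cc(Br)ccc1F
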